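The ratio of other capture product to target is what the two earlier runs offer me, and the flask asked about has a charge ratio lying between theirs.

| flask | substrate | first nucleophile | second nucleophile | remark | time |
|---|---|---|---|---|---|
| Wednesday's | 0.20 M | 0.50 equiv | 1.3 equiv | run made earlier |  |
| Tuesday's | 0.20 M | 2 equiv | 1.3 equiv | run made earlier |  |
| flask | 0.20 M | 1.00 equiv | 1.30 equiv |  | 12 h |

| run | time / h | other capture product / % | target / % | substrate / % |
|---|---|---|---|---|
| Wednesday's | 1.50 | 16 | 4 | 77 |
| Wednesday's | 4.00 | 41 | 10 | 52 |
| Wednesday's | 8.00 | 57 | 17 | 28 |
| Wednesday's | 12.0 | 64 | 15 | 16 |
| Tuesday's | 1.00 | 9 | 8 | 82 |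
| Tuesday's | 2.00 | 17 | 12 | 73 |
| Tuesday's | 5.00 | 35 | 22 | 37 |
| Tuesday's | 12.0 | 43 | 28 | 12 |

(each reading ± 2 percentage points)

1. share of other capture product in other capture product plus target at 10 min
2. share of other capture product in other capture product plus target at 80 min
3. share of other capture product in other capture product plus target at 12 h

- the numbers in the tables scatter with a standard deviation of 2 percentage points
- steps that have been proposed: substrate <-> intermediate; first nucleophile + intermediate -> target; second nucleophile + intermediate -> other capture product; first nucleophile + target -> over-reaction product; second nucleophile -> decomposed reagent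

By the proposed steps both products come from one intermediate, so their ratio should follow a constant times c(second nucleophile)/c(first nucleophile). The ratio reads 4.10 in Wednesday's run at 4.00 h and 1.42 in Tuesday's run at 2.00 h. Dividing each by its charged ratio gives 1.58 and 2.18. I take the mean, 1.88, as a reading of the selectivity factor: how many times more readily the intermediate takes second nucleophile than first at equal concentrations.

Two extreme versions of the flask can be solved in the head. An intermediate that does not discriminate, the symmetric case, gives the share of the charge, 56.5%. One that takes nothing but second nucleophile gives 100%. The factor exceeds one, so I expect the flask at 70.9% while both nucleophiles stand near their charges, above the symmetric share and below 100%. Later, capture takes a fraction of the second nucleophile's charge 1.88 times as fast as of the first's, so I expect that to lower the share, while over-reaction of target raises it.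

The forecast gives 69% at 10 min, 69% at 80 min and 72% at 12 h, holding that “the intermediate stays small and its reversibility doesn't affect the split”. It takes the factor as 1.7, so its start is lower than mine.

The flask gives 73.0%, 72.4% and 71.1%, and the forecast is right within the margin at each time.

    substrate ⇌ intermediate (K = 0.0890, k = 0.00370 min⁻¹)
    first nucleophile + intermediate → target (k = 0.230 M⁻¹ min⁻¹)
    second nucleophile + intermediate → other capture product (k = 0.480 M⁻¹ min⁻¹)
    first nucleophile + target → over-reaction product (k = 0.00270 M⁻¹ min⁻¹)
    second nucleophile → decomposed reagent (k = 5.50 × 10⁻⁴ min⁻¹)

At 12.0 h the flask holds 33.7% of its second nucleophile and 67.6% of its first. I carry the factor to a neighbour flask charged with 2.50 equiv of first nucleophile. There the factor gives 49.4% at the start, and the neighbour stands at 52.0% at 10 min. At 12 h that neighbour stands at 58.9%, with 18.2% over-reaction product.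

(The runs are calculated from invented constants, and the scatter is random.)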